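**Assumption:** the SMILES is read as (3S,5R,8R,9R,10S)-polypoda-13E,17E,21-triene-3β,8α-diol (trans-decalin, 5α-H, 10β-Me, 9β side chain). Drimane numbering is used for the bicyclic core (C11 on C9, C12 = 8-Me). The route is a paper design; no step has been run, and selectivities are predictions from analogy.

## Retrosynthetic overview

1. C11–C12: alkylation of a C11 sulfone carbanion with (2E,6E)-farnesyl bromide, then reductive desulfonylation; the all-E chain is bought intact.
2. C9–C11 and the C9 stereocentre: decarboxylative [3,3] Claisen rearrangement of a 7β-allylic tosylacetate (key step), followed by Markovnikov hydration of the resulting Δ7 olefin to 8α-OH.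
3. 7-Oxygen/Δ8 olefin: Wharton transposition of a carvone-type enone, then Mitsunobu inversion at C7.
4. Ring A (C3–C4 bond, gem-dimethyl, 3β-OH): HAT-initiated radical cyclisation of the isopropenyl group onto a pendant aldehyde.
5. Ring B is the ring of (R)-carvone (bought, supplies C5); C10 is set by two α′-alkylations. Ring order: B (bought) → A.

## Route

**Step 1**
Reactants: 1, (R)-(−)-carvone
Product: 2, (5R,6S)-6-methylcarvone (trans major; the C6 epimer ratio is irrelevant because C6 is re-enolised in step 2)
Conditions: LDA, THF, −78 °C; MeI, −78 → −20 °C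
Reagents that add atoms: iodomethane, CI
Why: Kinetic α′-enolate alkylation of the enone puts the future C10 methyl on the carvone ring.

**Step 2**
Reactants: 2
Product: 3, (5S,6S)-6-allyl-2,6-dimethyl-5-(prop-1-en-2-yl)cyclohex-2-en-1-one (allyl trans, methyl cis to isopropenyl)
Conditions: LDA, THF, −20 → 0 °C; allyl bromide, DMPU, −78 °C → rt
Reagents that add atoms: allyl bromide, C=CCBr
Why: Second α′-enolate alkylation occurs anti to the adjacent isopropenyl group, so the bought C5 centre sets the quaternary C10 (10β-Me, C1 chain α).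

**Step 3**
Reactants: 3
Product: 4, 3-[(1S,6S)-1,3-dimethyl-2-oxo-6-(prop-1-en-2-yl)cyclohex-3-en-1-yl]propanal
Conditions: PdCl2(PhCN)2 (10 mol %), CuCl2·2H2O (10 mol %), AgNO2 (5 mol %), O2 (1 atm), t-BuOH/MeNO2 15:1, rt
Reagents that add atoms: dioxygen as terminal oxidant (O delivered via nitrite), O=O
Why: Nitrite-modified, aldehyde-selective (anti-Markovnikov) Wacker oxidation converts only the monosubstituted allyl olefin; the 1,1-disubstituted isopropenyl and the enone olefin are inert.

**Step 4**
Reactants: 4
Product: 5, 3β-hydroxy-11-nordrim-7-en-9-one = (4aS,6S,8aS)-6-hydroxy-2,5,5,8a-tetramethyl-4a,5,6,7,8,8a-hexahydronaphthalen-1(4H)-one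
Conditions: Fe(acac)3 (1 equiv), PhSiH3 (2.5 equiv), EtOH/(CH2OH)2, 60 °C, Ar
Reagents that add atoms: none (only H from PhSiH3/EtOH)
Why: Metal-hydride HAT to the isopropenyl CH2 gives the tertiary C4 radical, which adds 6-exo to the aldehyde carbon (radical–carbonyl cyclisation), creating the gem-dimethyl and C3–OH; the trans ring fusion is fixed by the trans-diequatorial C5/C10 tethers and the C–O bond is expected equatorial (3β) in the chair transition state.

**Step 5**
Reactants: 5
Product: 6, 7α,8α-epoxy-3β-hydroxy-11-nordriman-9-one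
Conditions: 30% H2O2, aq. NaOH, MeOH, 0 °C → rt
Reagents that add atoms: hydrogen peroxide, OO
Why: Weitz–Scheffer nucleophilic epoxidation; hydroperoxide attacks C7 axially from the α face (syn to H-5α, away from the 10β-Me), as carvone itself gives the trans epoxide.

**Step 6**
Reactants: 6
Product: 7, 11-nordrim-8-ene-3β,7α-diol
Conditions: N2H4·H2O, AcOH (cat.), MeOH, 0 °C → rt
Reagents that add atoms: none (N2 is lost)
Why: Wharton transposition turns the epoxy ketone into the 1,3-transposed allylic alcohol (C9 becomes =CH, Δ8), retaining the C7–O bond and hence the 7α configuration.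

**Step 7**
Reactants: 7; 8, (p-tolylsulfonyl)acetic acid
Product: 9, 3β-hydroxy-11-nordrim-8-en-7β-yl (p-tolylsulfonyl)acetate
Conditions: PPh3, DIAD, toluene/THF, 0 °C → rt
Reagents that add atoms: none beyond reactant 8
Why: Mitsunobu esterification inverts the allylic C7 carbinol to the 7β ester needed for β-face delivery, while the neopentyl 3β-OH next to the gem-dimethyl is expected to be unreactive.

**Step 8 (key step)**
Reactants: 9
Product: 10, 11-(p-tolylsulfonyl)drim-7-en-3β-ol (9β-CH2Ts, 9α-H, Δ7)
Conditions: BSA (3 equiv), KOAc (0.1 equiv), toluene, 110 °C; then K2CO3, MeOH workup (cleaves the transient 3-OTMS)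
Reagents that add atoms: none (CO2 is lost; silyl groups are transient)
Why: Decarboxylative Ireland-type [3,3] Claisen rearrangement of the silyl ketene acetal forms the C9–C11 bond suprafacially, so the 7β C–O stereocentre is transferred to C9 (β-CH2Ts); loss of CO2 leaves the sulfone handle and the alkene moves to C7=C8.

**Step 9**
Reactants: 10
Product: 11, 11-(p-tolylsulfonyl)drimane-3β,8α-diol
Conditions: Mn(dpm)3 (10 mol %), PhSiH3, O2 (1 atm), i-PrOH/CH2Cl2, 0 °C → rt; then PPh3
Reagents that add atoms: dioxygen, O=O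
Why: Mukaiyama (HAT) Markovnikov hydration gives the tertiary C8 radical, which should be trapped by O2 from the equatorial α face because the axial β face is 1,3-diaxial to the 10β-Me, giving 8α-OH/8β-Me.

**Step 10**
Reactants: 11; 12, (2E,6E)-farnesyl bromide
Product: 13, 11ξ-(p-tolylsulfonyl)polypoda-13E,17E,21-triene-3β,8α-diol (C11 epimers)
Conditions: n-BuLi (3.2 equiv), THF/DMPU, −78 °C; 12, −78 → −20 °C
Reagents that add atoms: none beyond reactant 12
Why: The α-sulfonyl carbanion (generated after the two alkoxides) is alkylated SN2 by the allylic bromide, forming C11–C12 without touching the pre-set E olefins; hindered lithium alkoxides do not compete at low temperature.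

**Step 11**
Reactants: 13
Product: 14, target, (3S,5R,8R,9R,10S)-polypoda-13E,17E,21-triene-3β,8α-diol
Conditions: 6% Na(Hg), Na2HPO4, MeOH/THF, −20 °C → rt
Reagents that add atoms: none
Why: Reductive desulfonylation cleaves the alkyl–sulfonyl bond; isolated trisubstituted olefins and free hydroxyls are inert, and there is no β-leaving group (8-OH is γ).

## Compound list

1 | (R)-(−)-carvone | O=C1C[C@H](C(C)=C)CC=C1C | starting material
2 | (5R,6S)-6-methylcarvone | C[C@H]1[C@H](C(C)=C)CC=C(C)C1=O | intermediate
3 | (5S,6S)-6-allyl-6-methylcarvone (allyl trans to isopropenyl) | C=CC[C@@]1(C)[C@H](C(C)=C)CC=C(C)C1=O | intermediate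
4 | 3-[(1S,6S)-1,3-dimethyl-2-oxo-6-(prop-1-en-2-yl)cyclohex-3-en-1-yl]propanal | O=CCC[C@@]1(C)[C@H](C(C)=C)CC=C(C)C1=O | intermediate
5 | 3β-hydroxy-11-nordrim-7-en-9-one | O=C1[C@@]2(C)CC[C@H](O)C(C)(C)[C@@H]2CC=C1C | intermediate
6 | 7α,8α-epoxy-3β-hydroxy-11-nordriman-9-one | O=C1[C@@]2(C)CC[C@H](O)C(C)(C)[C@@H]2C[C@H]3O[C@@]13C | intermediate
7 | 11-nordrim-8-ene-3β,7α-diol | CC1=C[C@@]2(C)CC[C@H](O)C(C)(C)[C@@H]2C[C@H]1O | intermediate
8 | (p-tolylsulfonyl)acetic acid | Cc1ccc(cc1)S(=O)(=O)CC(=O)O | starting material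
9 | 3β-hydroxy-11-nordrim-8-en-7β-yl (p-tolylsulfonyl)acetate | CC1=C[C@@]2(C)CC[C@H](O)C(C)(C)[C@@H]2C[C@@H]1OC(=O)CS(=O)(=O)c1ccc(C)cc1 | intermediate
10 | 11-(p-tolylsulfonyl)drim-7-en-3β-ol | Cc1ccc(cc1)S(=O)(=O)C[C@@H]1[C@@]2(C)CC[C@H](O)C(C)(C)[C@@H]2CC=C1C | intermediate
11 | 11-(p-tolylsulfonyl)drimane-3β,8α-diol | Cc1ccc(cc1)S(=O)(=O)C[C@@H]1[C@@]2(C)CC[C@H](O)C(C)(C)[C@@H]2CC[C@@]1(C)O | intermediate
12 | (2E,6E)-farnesyl bromide | CC(C)=CCC/C(C)=C/CC/C(C)=C/CBr | starting material
13 | 11ξ-(p-tolylsulfonyl)polypoda-13E,17E,21-triene-3β,8α-diol | CC(C)=CCC/C(C)=C/CC/C(C)=C/CC([C@@H]1[C@@]2(C)CC[C@H](O)C(C)(C)[C@@H]2CC[C@@]1(C)O)S(=O)(=O)c1ccc(C)cc1 | intermediate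
14 | (3S,5R,8R,9R,10S)-polypoda-13E,17E,21-triene-3β,8α-diol | CC(C)=CCC/C(C)=C/CC/C(C)=C/CC[C@@H]1[C@@]2(C)CC[C@H](O)C(C)(C)[C@@H]2CC[C@@]1(C)O | target

## Summary

Total steps: 11. Longest linear sequence: 11 (from (R)-carvone; 8 and 12 are purchased).

Three steps most likely to fail, each with a fallback that changes the approach:

- **Step 4 (radical cyclisation onto the aldehyde).** Risks are incomplete 3β selectivity, simple alkene reduction, or aldehyde reduction. Fallback: close ring A by intramolecular nitrile oxide–alkene cycloaddition (oxime of 4, NaOCl) onto the isopropenyl group, cleave the isoxazoline N–O bond to the 3-keto-4-hydroxymethyl compound, deoxygenate the CH2OH, and reduce the 3-ketone with NaBH4 (axial hydride delivery gives 3β-OH).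
- **Step 8 (Claisen from a pseudo-equatorial 7β ester to C9 beside quaternary C10).** The boat-like transition state and the neighbouring 10β-Me may slow the rearrangement or favour elimination. Fallback: [2,3]-Wittig–Still rearrangement of the 7β-O-CH2SnBu3 ether (n-BuLi, −78 °C) to the 9β-CH2OH compound (3β-hydroxydrimenol), then PhSSPh/Bu3P and oxidation to the same C11 sulfone.
- **Step 9 (face selectivity of the C8 hydration).** The 8β-OH epimer could form competitively. Fallback: ionic two-step hydration, i.e. mCPBA epoxidation of Δ7 from the open α face and LiAlH4 opening at the less substituted C7 to give the 8α-ol.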